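**Retrosynthetic overview**

1. Core numbering: ring B = C1(=O)–C2(OH)=C3(Me)–C4(Me)(side chain)–C4a=C8a; ring A = C4a–C5–C6–C7(=O)–C8(Me)(CH2OAc)–C8a. The end game on a bicyclic dienone is C8 hydroxymethylation/acetylation, C7 oxidation, B-alkyl Suzuki coupling of a C4 vinyl group (from C4 ethynyl) and epoxidation/isomerisation to the C2 diosphenol.
2. Key disconnection: ring B is cut at C1–C8a and C4–C4a into a ring A vinyllithium (C8a–Li, C8a=C4a) and the four-membered 3,4-dimethyl-4-alkynylcyclobut-2-enone (C1–C2–C3–C4). Forward: 1,2-addition, conrotatory 4π opening of the cyclobutenolate and disrotatory 6π closure enlarge the four-membered ring by C8a and C4a; dehydrogenation in the same flask restores C4a=C8a.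
3. Enabling feature: ring B is a 4,4-disubstituted cyclohexa-2,5-dienone in which the C1 carbonyl carbon and the quaternary C4 are bridged by the C8a=C4a alkene shared with ring A. These are exactly the atoms of a trienolate C4a=C8a–C1(O−)=C2–C3=C4.
4. Stereochemistry: C4 is set in the key step by relay from a temporary tertiary C8 centre of ring A (pseudoaxial methyl) and the methyl/alkynyl size difference on the cyclobutenone. C8 is later rebuilt as the quaternary centre by catalyst-controlled hydroxymethylation.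
5. Order of ring formation: ring A is bought as a six-membered ring; the four-membered ring comes from a ketene/ynol ether [2+2] cycloaddition; ring B arises from it by the two-carbon ring expansion.

Key step: step 9

Remark: the core numbering above is used throughout; α is the face of the C4 methyl group of the target and β the face of the C4 side chain; cyclobutenone 16 is used as the racemate because its stereocentre becomes trigonal in step 9.

Step 1
Reactants: 1 2-methylcyclohex-2-en-1-one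
Product: 2 (S)-2-methylcyclohex-2-en-1-ol
Conditions: (R)-1-methyl-3,3-diphenyltetrahydro-1H,3H-pyrrolo[1,2-c][1,3,2]oxazaborole (cat.), BH3·THF, THF, −20 °C; MeOH
Reagents that add atoms: none
Why: Corey–Bakshi–Shibata reduction, in which the 2-methylalkenyl arm of the enone acts as the large substituent so that hydride is delivered to one carbonyl face and the carbinol carbon (future C7) should form with S configuration under catalyst control.

Step 2
Reactants: 2 (S)-2-methylcyclohex-2-en-1-ol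
Product: 3 1-methoxy-4-({[(1S)-2-methylcyclohex-2-en-1-yl]oxy}methyl)benzene
Conditions: NaH, 4-methoxybenzyl chloride, Bu4NI (cat.), THF/DMF, 0 → 20 °C
Reagents that add atoms: 4-methoxybenzyl chloride COc1ccc(CCl)cc1
Why: Williamson ether synthesis on the sodium alkoxide, which does not touch the stereocentre.

Step 3
Reactants: 3 1-methoxy-4-({[(1S)-2-methylcyclohex-2-en-1-yl]oxy}methyl)benzene
Product: 5 (1S,2R,3S)-3-[(4-methoxybenzyl)oxy]-2-methylcyclohexan-1-ol, via alkylborane 4 (not isolated)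
Conditions: 9-BBN, THF, 65 °C; then NaOH, 30% H2O2, 0 → 20 °C
Reagents that add atoms: hydrogen peroxide OO
Why: Hydroboration–oxidation, in which 9-BBN adds H and B syn across the trisubstituted alkene from the face anti to the allylic ether with boron on the less substituted carbon, so that the methyl-bearing carbon (future C8) is set with methyl cis to the ether and oxidation with retention gives the alcohol.

Step 4
Reactants: 5 (1S,2R,3S)-3-[(4-methoxybenzyl)oxy]-2-methylcyclohexan-1-ol
Product: 6 (2S,3S)-3-[(4-methoxybenzyl)oxy]-2-methylcyclohexan-1-one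
Conditions: Dess–Martin periodinane, CH2Cl2, 20 °C
Reagents that add atoms: none
Why: Dess–Martin oxidation of the secondary alcohol under near-neutral conditions that should leave the adjacent, now epimerisable, methyl-bearing centre untouched.

Step 5
Reactants: 6 (2S,3S)-3-[(4-methoxybenzyl)oxy]-2-methylcyclohexan-1-one
Product: 7 N'-[(1E,2R,3S)-3-[(4-methoxybenzyl)oxy]-2-methylcyclohexylidene]-2,4,6-triisopropylbenzenesulfonohydrazide
Conditions: 2,4,6-triisopropylbenzenesulfonyl hydrazide, THF, 20 °C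
Reagents that add atoms: 2,4,6-triisopropylbenzenesulfonyl hydrazide CC(C)c1cc(C(C)C)c(S(=O)(=O)NN)c(C(C)C)c1
Why: Acid-free condensation gives the arylsulfonylhydrazone needed for the Shapiro reaction, with the sulfonamide nitrogen anti to the substituted α-carbon.

Step 6
Reactants: 8 but-1-yn-1-yl(trimethyl)silane
Product: 10 2-methyl-4-(trimethylsilyl)but-3-ynoic acid (racemic), via propargyllithium 9 (not isolated)
Conditions: n-BuLi, TMEDA, THF, −78 → −20 °C; CO2, −78 °C; aq. HCl
Reagents that add atoms: carbon dioxide O=C=O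
Why: Propargylic lithiation of the silylalkyne and carboxylation of the propargyl/allenyl anion at the carbon remote from the bulky silyl terminus give the α-alkynyl acid, and no stereocontrol is needed because this carbon becomes trigonal twice later.

Step 7
Reactants: 10 2-methyl-4-(trimethylsilyl)but-3-ynoic acid, 11 ethoxyethyne
Product: 14 3-ethoxy-4-methyl-4-[(trimethylsilyl)ethynyl]cyclobut-2-en-1-one (racemic), via acid chloride 12 (not isolated), via ketene 13 (not isolated)
Conditions: (COCl)2, DMF (cat.), CH2Cl2, 0 → 20 °C; evaporate; then 11, Et3N, Et2O, 0 → 20 °C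
Reagents that add atoms: none
Why: Dehydrochlorination of the acid chloride gives the disubstituted ketene, which undergoes [2+2] cycloaddition with the ynol ether (nucleophilic alkyne carbon to the ketene carbonyl carbon) to give the 3-ethoxycyclobutenone with the quaternary carbon next to the carbonyl group.

Step 8
Reactants: 14 3-ethoxy-4-methyl-4-[(trimethylsilyl)ethynyl]cyclobut-2-en-1-one
Product: 16 3,4-dimethyl-4-[(trimethylsilyl)ethynyl]cyclobut-2-en-1-one (racemic), via lithium alkoxide 15 (not isolated)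
Conditions: MeLi, THF, −78 °C; then 1 M HCl, 0 °C
Reagents that add atoms: methyllithium [Li]C
Why: 1,2-Addition of methyllithium to the vinylogous ester followed by acid-induced ionisation and hydrolysis of the enol ether (Stork–Danheiser-type transposition) moves the carbonyl group next to the quaternary carbon and leaves the new methyl on the β-carbon.

Step 9
Reactants: 7 N'-[(1E,2R,3S)-3-[(4-methoxybenzyl)oxy]-2-methylcyclohexylidene]-2,4,6-triisopropylbenzenesulfonohydrazide, 16 3,4-dimethyl-4-[(trimethylsilyl)ethynyl]cyclobut-2-en-1-one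
Product: 22 (4R,7S,8R)-7-[(4-methoxybenzyl)oxy]-3,4,8-trimethyl-4-[(trimethylsilyl)ethynyl]-5,6,7,8-tetrahydronaphthalen-1(4H)-one, via vinyllithium 17 (not isolated), via lithium cyclobutenolate 18 (not isolated), via lithium trienolate 19 (not isolated), via lithium cyclohexadienolate 20 (not isolated), via bromo ketone 21 (not isolated)
Conditions: 7, n-BuLi (2 equiv), THF, −78 → −10 °C; then 16, −78 → 20 °C; then NBS, −78 °C; then DBU, −78 → 20 °C
Reagents that add atoms: none
Why: Shapiro fragmentation of 7 gives vinyllithium 17, which adds 1,2 to the strained, non-enolisable carbonyl of 16 on the face anti to the C4 methyl group (syn to the rod-shaped alkynyl group) to give 18, whose alkoxide drives a conrotatory 4π opening of the C1–C4 bond with O− rotating outward, so that the ring A alkenyl group and the C4 methyl turn inward and the all-cisoid trienolate 19 forms directly. Thermal disrotatory 6π electrocyclisation of 19 between C4 and C4a then closes ring B as the cyclohexadienolate 20, so that the four-membered ring C1–C2–C3–C4 has been enlarged by the two alkene carbons C8a and C4a of ring A; the closest known reaction type is the oxyanion-accelerated electrocyclic ring expansion of cyclobutenones by alkenyllithium reagents to cyclohexenones. Ring B is the only ring closed (6π, disrotatory), ring A being carried in intact. The new quaternary stereocentre C4 is controlled by two elements, the triene geometry (methyl inward, alkynyl outward) and bond formation on the face of the ring A alkene opposite the C8 methyl, which A(1,2) strain with the C8a substituent holds pseudoaxial, and together they place the alkynyl group β and the C4 methyl α; both enantiomers of 16 converge because C4 is trigonal in 19, and C4a is only a transient stereocentre. Enolate 20 is brominated at C8a anti to the C8 methyl, and anti-periplanar E2 loss of HBr with DBU can then only involve the C4a hydrogen (the C8 hydrogen is syn to bromine), which restores the C4a=C8a alkene in conjugation with C1. The step needs 1,2- rather than 1,4-addition (lithium counter-ion, fully substituted β-carbon), face selectivity in addition and ring closure (methyl versus alkynyl size, axial C8 methyl) and regioselective dehydrogenation (the stereoelectronic argument above).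

Step 10
Reactants: 22 (4R,7S,8R)-7-[(4-methoxybenzyl)oxy]-3,4,8-trimethyl-4-[(trimethylsilyl)ethynyl]-5,6,7,8-tetrahydronaphthalen-1(4H)-one
Product: 24 (4S,7S,8R)-4-ethynyl-2-hydroxy-7-[(4-methoxybenzyl)oxy]-3,4,8-trimethyl-5,6,7,8-tetrahydronaphthalen-1(4H)-one, via epoxy ketone 23 (not isolated)
Conditions: 30% H2O2, NaOH, MeOH, 0 → 20 °C; then KOH, t-BuOH/H2O, 60 °C; aq. NH4Cl
Reagents that add atoms: potassium hydroxide [K+].[OH-]
Why: Weitz–Scheffer epoxidation attacks only the trisubstituted C2=C3 enone (the C4a=C8a enone is tetrasubstituted), methanolic hydroxide cleaves the alkynylsilane, and hydroxide opening of the epoxy ketone at C2 followed by β-elimination of the C3 oxygen gives the enolised 1,2-dione (diosphenol), so the epoxide configuration is inconsequential.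

Step 11
Reactants: 24 (4S,7S,8R)-4-ethynyl-2-hydroxy-7-[(4-methoxybenzyl)oxy]-3,4,8-trimethyl-5,6,7,8-tetrahydronaphthalen-1(4H)-one
Product: 25 (4S,7S,8R)-4-ethynyl-7-[(4-methoxybenzyl)oxy]-3,4,8-trimethyl-2-[(triisopropylsilyl)oxy]-5,6,7,8-tetrahydronaphthalen-1(4H)-one
Conditions: TIPSOTf, 2,6-lutidine, CH2Cl2, −78 → 0 °C
Reagents that add atoms: triisopropylsilyl trifluoromethanesulfonate CC(C)[Si](OS(=O)(=O)C(F)(F)F)(C(C)C)C(C)C
Why: O-Silylation of the acidic enol by the silyl triflate and a hindered pyridine base protects the diosphenol as a robust silyl enol ether.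

Step 12
Reactants: 25 (4S,7S,8R)-4-ethynyl-7-[(4-methoxybenzyl)oxy]-3,4,8-trimethyl-2-[(triisopropylsilyl)oxy]-5,6,7,8-tetrahydronaphthalen-1(4H)-one
Product: 26 (4S,7S,8R)-4-ethenyl-7-[(4-methoxybenzyl)oxy]-3,4,8-trimethyl-2-[(triisopropylsilyl)oxy]-5,6,7,8-tetrahydronaphthalen-1(4H)-one
Conditions: H2 (1 atm), Pd/CaCO3 poisoned with Pb(OAc)2, quinoline, EtOAc, 20 °C
Reagents that add atoms: none
Why: Lindlar semihydrogenation reduces the terminal alkyne to the vinyl group and should stop there, the tetrasubstituted enone alkenes and the benzylic ether being inert to the poisoned catalyst.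

Step 13
Reactants: 27 but-2-yn-1-ol
Product: 28 tert-butyl(but-2-yn-1-yloxy)dimethylsilane
Conditions: TBSCl, imidazole, DMF, 20 °C
Reagents that add atoms: tert-butyldimethylsilyl chloride CC(C)(C)[Si](C)(C)Cl
Why: Imidazole-mediated silylation of the primary alcohol.

Step 14
Reactants: 28 tert-butyl(but-2-yn-1-yloxy)dimethylsilane
Product: 30 (E)-tert-butyl[(3-iodobut-2-en-1-yl)oxy]dimethylsilane, via vinylzirconocene 29 (not isolated)
Conditions: Cp2Zr(H)Cl (excess), THF, 50 °C; then I2, 0 °C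
Reagents that add atoms: iodine II
Why: Hydrozirconation adds H–Zr syn and, under equilibrating conditions with excess reagent, places zirconium on the less hindered methyl-bearing carbon, and iodinolysis with retention gives the E vinyl iodide.

Step 15
Reactants: 26 (4S,7S,8R)-4-ethenyl-7-[(4-methoxybenzyl)oxy]-3,4,8-trimethyl-2-[(triisopropylsilyl)oxy]-5,6,7,8-tetrahydronaphthalen-1(4H)-one, 30 (E)-tert-butyl[(3-iodobut-2-en-1-yl)oxy]dimethylsilane
Product: 32 (4S,7S,8R)-4-[(E)-5-(tert-butyldimethylsilyloxy)-3-methylpent-3-en-1-yl]-7-[(4-methoxybenzyl)oxy]-3,4,8-trimethyl-2-[(triisopropylsilyl)oxy]-5,6,7,8-tetrahydronaphthalen-1(4H)-one, via alkylborane 31 (not isolated)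
Conditions: 26, 9-BBN, THF, 20 °C; then 30, PdCl2(dppf), AsPh3, Cs2CO3, DMF/H2O, 20 °C
Reagents that add atoms: none
Why: Hydroboration of the neopentyl-type vinyl group with 9-BBN (boron at the terminal carbon) and B-alkyl Suzuki–Miyaura coupling with the vinyl iodide with retention of alkene geometry build the C4 side chain with its E trisubstituted alkene.

Step 16
Reactants: 32 (4S,7S,8R)-4-[(E)-5-(tert-butyldimethylsilyloxy)-3-methylpent-3-en-1-yl]-7-[(4-methoxybenzyl)oxy]-3,4,8-trimethyl-2-[(triisopropylsilyl)oxy]-5,6,7,8-tetrahydronaphthalen-1(4H)-one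
Product: 33 (4S,7S,8R)-4-[(E)-5-(tert-butyldimethylsilyloxy)-3-methylpent-3-en-1-yl]-7-hydroxy-3,4,8-trimethyl-2-[(triisopropylsilyl)oxy]-5,6,7,8-tetrahydronaphthalen-1(4H)-one
Conditions: DDQ, CH2Cl2/pH 7 buffer, 0 °C
Reagents that add atoms: none
Why: Oxidative cleavage of the 4-methoxybenzyl ether by DDQ (benzylic hydride abstraction, then hydrolysis of the oxocarbenium ion) frees the C7 hydroxyl while the silyl ethers remain.

Step 17
Reactants: 33 (4S,7S,8R)-4-[(E)-5-(tert-butyldimethylsilyloxy)-3-methylpent-3-en-1-yl]-7-hydroxy-3,4,8-trimethyl-2-[(triisopropylsilyl)oxy]-5,6,7,8-tetrahydronaphthalen-1(4H)-one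
Product: 34 (4S,8R)-4-[(E)-5-(tert-butyldimethylsilyloxy)-3-methylpent-3-en-1-yl]-3,4,8-trimethyl-2-[(triisopropylsilyl)oxy]-5,6-dihydronaphthalene-1,7(4H,8H)-dione
Conditions: Dess–Martin periodinane, pyridine, CH2Cl2, 20 °C
Reagents that add atoms: none
Why: Dess–Martin oxidation gives the C7 ketone, and the C8 configuration no longer matters because this centre is enolised in the next step.

Step 18
Reactants: 34 (4S,8R)-4-[(E)-5-(tert-butyldimethylsilyloxy)-3-methylpent-3-en-1-yl]-3,4,8-trimethyl-2-[(triisopropylsilyl)oxy]-5,6-dihydronaphthalene-1,7(4H,8H)-dione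
Product: 35 (S)-4-[(E)-5-(tert-butyldimethylsilyloxy)-3-methylpent-3-en-1-yl]-3,4,8-trimethyl-2-[(triisopropylsilyl)oxy]-7-[(trimethylsilyl)oxy]-5,6-dihydronaphthalen-1(4H)-one
Conditions: TMSOTf, Et3N, CH2Cl2, 0 → 20 °C
Reagents that add atoms: trimethylsilyl trifluoromethanesulfonate C[Si](C)(C)OS(=O)(=O)C(F)(F)F
Why: Soft enolisation under equilibrating conditions silylates the C7 ketone toward C8, which gives the more substituted, diene-conjugated enol ether, the C1 carbonyl group having no α-hydrogen.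

Step 19
Reactants: 35 (S)-4-[(E)-5-(tert-butyldimethylsilyloxy)-3-methylpent-3-en-1-yl]-3,4,8-trimethyl-2-[(triisopropylsilyl)oxy]-7-[(trimethylsilyl)oxy]-5,6-dihydronaphthalen-1(4H)-one
Product: 36 (4S,8S)-4-[(E)-5-(tert-butyldimethylsilyloxy)-3-methylpent-3-en-1-yl]-8-(hydroxymethyl)-3,4,8-trimethyl-2-[(triisopropylsilyl)oxy]-5,6-dihydronaphthalene-1,7(4H,8H)-dione
Conditions: aq. HCHO, Sc(OTf)3 (cat.), C2-symmetric 6,6'-bis(1-hydroxy-2,2-dimethylpropyl)-2,2'-bipyridine (cat.; whichever enantiomer delivers 8S), DME/H2O, −20 °C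
Reagents that add atoms: formaldehyde C=O
Why: Catalytic asymmetric Mukaiyama-type hydroxymethylation in aqueous medium, in which the chiral scandium–bipyridine complex activates formaldehyde and selects the enol ether face, so that bond formation at C8 (the α-carbon, C4a being deactivated as the β-carbon of the C1 enone) should create the quaternary centre with the hydroxymethyl group α (8S) under catalyst control.

Step 20
Reactants: 36 (4S,8S)-4-[(E)-5-(tert-butyldimethylsilyloxy)-3-methylpent-3-en-1-yl]-8-(hydroxymethyl)-3,4,8-trimethyl-2-[(triisopropylsilyl)oxy]-5,6-dihydronaphthalene-1,7(4H,8H)-dione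
Product: 37 [(1S,5S)-5-[(E)-5-(tert-butyldimethylsilyloxy)-3-methylpent-3-en-1-yl]-1,5,6-trimethyl-2,8-dioxo-7-[(triisopropylsilyl)oxy]-1,2,3,4,5,8-hexahydronaphthalen-1-yl]methyl acetate
Conditions: Ac2O, pyridine, 4-(dimethylamino)pyridine (cat.), CH2Cl2, 0 °C
Reagents that add atoms: acetic anhydride CC(=O)OC(C)=O
Why: Acetylation of the neopentyl primary alcohol by nucleophilic catalysis, carried out directly to forestall retro-aldol loss of formaldehyde.

Step 21
Reactants: 37 [(1S,5S)-5-[(E)-5-(tert-butyldimethylsilyloxy)-3-methylpent-3-en-1-yl]-1,5,6-trimethyl-2,8-dioxo-7-[(triisopropylsilyl)oxy]-1,2,3,4,5,8-hexahydronaphthalen-1-yl]methyl acetate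
Product: 38 CNP0512382.1
Conditions: HF·pyridine, pyridine, THF, 0 → 20 °C
Reagents that add atoms: none
Why: Fluoride-mediated desilylation removes the primary silyl ether and the silyl enol ether, while the acetate and the non-enolisable β-acetoxy ketone at C8 should survive.

**Compound list**

1 | 2-methylcyclohex-2-en-1-one | CC1=CCCCC1=O | starting material
2 | (S)-2-methylcyclohex-2-en-1-ol | CC1=CCCC[C@@H]1O | intermediate
3 | 1-methoxy-4-({[(1S)-2-methylcyclohex-2-en-1-yl]oxy}methyl)benzene | CC1=CCCC[C@@H]1OCc1ccc(OC)cc1 | intermediate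
4 | 9-{3-[(4-methoxybenzyl)oxy]-2-methylcyclohexyl}-9-borabicyclo[3.3.1]nonane (boron trans to methyl, methyl cis to the ether; configured as 5) | C[C@@H]1[C@@H](B2C3CCCC2CCC3)CCC[C@@H]1OCc1ccc(OC)cc1 | intermediate
5 | (1S,2R,3S)-3-[(4-methoxybenzyl)oxy]-2-methylcyclohexan-1-ol | C[C@@H]1[C@@H](O)CCC[C@@H]1OCc1ccc(OC)cc1 | intermediate
6 | (2S,3S)-3-[(4-methoxybenzyl)oxy]-2-methylcyclohexan-1-one | C[C@@H]1C(=O)CCC[C@@H]1OCc1ccc(OC)cc1 | intermediate
7 | N'-[(1E,2R,3S)-3-[(4-methoxybenzyl)oxy]-2-methylcyclohexylidene]-2,4,6-triisopropylbenzenesulfonohydrazide | C[C@@H]1/C(=N/NS(=O)(=O)c2c(C(C)C)cc(C(C)C)cc2C(C)C)CCC[C@@H]1OCc1ccc(OC)cc1 | intermediate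
8 | but-1-yn-1-yl(trimethyl)silane | CCC#C[Si](C)(C)C | starting material
9 | [1-methyl-3-(trimethylsilyl)prop-2-yn-1-yl]lithium | [Li]C(C)C#C[Si](C)(C)C | intermediate
10 | 2-methyl-4-(trimethylsilyl)but-3-ynoic acid (racemic) | CC(C#C[Si](C)(C)C)C(O)=O | intermediate
11 | ethoxyethyne | CCOC#C | starting material
12 | 2-methyl-4-(trimethylsilyl)but-3-ynoyl chloride | CC(C#C[Si](C)(C)C)C(Cl)=O | intermediate
13 | 2-methyl-4-(trimethylsilyl)but-1-en-3-yn-1-one (ketene) | CC(C#C[Si](C)(C)C)=C=O | intermediate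
14 | 3-ethoxy-4-methyl-4-[(trimethylsilyl)ethynyl]cyclobut-2-en-1-one (racemic) | CCOC1=CC(=O)C1(C)C#C[Si](C)(C)C | intermediate
15 | lithium 3-ethoxy-1,4-dimethyl-4-[(trimethylsilyl)ethynyl]cyclobut-2-en-1-olate (racemic, either C1 epimer) | [Li+].CCOC1=CC(C)([O-])C1(C)C#C[Si](C)(C)C | intermediate
16 | 3,4-dimethyl-4-[(trimethylsilyl)ethynyl]cyclobut-2-en-1-one (racemic) | CC1=CC(=O)C1(C)C#C[Si](C)(C)C | intermediate
17 | [(5S,6R)-5-[(4-methoxybenzyl)oxy]-6-methylcyclohex-1-en-1-yl]lithium | C[C@@H]1C([Li])=CCC[C@@H]1OCc1ccc(OC)cc1 | intermediate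
18 | lithium 1-[(5S,6R)-5-[(4-methoxybenzyl)oxy]-6-methylcyclohex-1-en-1-yl]-3,4-dimethyl-4-[(trimethylsilyl)ethynyl]cyclobut-2-en-1-olate, cyclohexenyl group trans to the C4 methyl (drawn from one enantiomer of 16; the other gives the C1,C4-bis-epimer) | [Li+].C[C@@H]1C(=CCC[C@@H]1OCc1ccc(OC)cc1)[C@]2([O-])C=C(C)[C@]2(C)C#C[Si](C)(C)C | intermediate
19 | lithium (1E,3E)-1-[(5S,6R)-5-[(4-methoxybenzyl)oxy]-6-methylcyclohex-1-en-1-yl]-3,4-dimethyl-6-(trimethylsilyl)hexa-1,3-dien-5-yn-1-olate | [Li+].C[C@@H]1C(=CCC[C@@H]1OCc1ccc(OC)cc1)/C([O-])=C\C(C)=C(/C)C#C[Si](C)(C)C | intermediate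
20 | lithium 7-[(4-methoxybenzyl)oxy]-3,4,8-trimethyl-4-[(trimethylsilyl)ethynyl]-4,4a,5,6,7,8-hexahydronaphthalen-1-olate (4-alkynyl β; 4-methyl, 4a-H, 7-O and 8-methyl α) | [Li+].C[C@H]1[C@@H](OCc3ccc(OC)cc3)CC[C@H]2C1=C([O-])C=C(C)[C@@]2(C)C#C[Si](C)(C)C | intermediate
21 | 8a-bromo-7-[(4-methoxybenzyl)oxy]-3,4,8-trimethyl-4-[(trimethylsilyl)ethynyl]-4a,5,6,7,8,8a-hexahydronaphthalen-1(4H)-one (Br and 4-alkynyl β; 4-methyl, 4a-H, 7-O and 8-methyl α) | C[C@H]1[C@@H](OCc3ccc(OC)cc3)CC[C@H]2[C@@]1(Br)C(=O)C=C(C)[C@@]2(C)C#C[Si](C)(C)C | intermediate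
22 | (4R,7S,8R)-7-[(4-methoxybenzyl)oxy]-3,4,8-trimethyl-4-[(trimethylsilyl)ethynyl]-5,6,7,8-tetrahydronaphthalen-1(4H)-one | C[C@H]1[C@@H](OCc3ccc(OC)cc3)CCC2=C1C(=O)C=C(C)[C@@]2(C)C#C[Si](C)(C)C | intermediate
23 | (4S,7S,8R)-2,3-epoxy-4-ethynyl-7-[(4-methoxybenzyl)oxy]-3,4,8-trimethyl-2,3,5,6,7,8-hexahydronaphthalen-1(4H)-one (β-epoxide drawn; its configuration is inconsequential) | C[C@H]1[C@@H](OCc4ccc(OC)cc4)CCC2=C1C(=O)[C@H]3O[C@@]3(C)[C@@]2(C)C#C | intermediate
24 | (4S,7S,8R)-4-ethynyl-2-hydroxy-7-[(4-methoxybenzyl)oxy]-3,4,8-trimethyl-5,6,7,8-tetrahydronaphthalen-1(4H)-one | C[C@H]1[C@@H](OCc3ccc(OC)cc3)CCC2=C1C(=O)C(O)=C(C)[C@@]2(C)C#C | intermediate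
25 | (4S,7S,8R)-4-ethynyl-7-[(4-methoxybenzyl)oxy]-3,4,8-trimethyl-2-[(triisopropylsilyl)oxy]-5,6,7,8-tetrahydronaphthalen-1(4H)-one | C[C@H]1[C@@H](OCc3ccc(OC)cc3)CCC2=C1C(=O)C(O[Si](C(C)C)(C(C)C)C(C)C)=C(C)[C@@]2(C)C#C | intermediate
26 | (4S,7S,8R)-4-ethenyl-7-[(4-methoxybenzyl)oxy]-3,4,8-trimethyl-2-[(triisopropylsilyl)oxy]-5,6,7,8-tetrahydronaphthalen-1(4H)-one | C[C@H]1[C@@H](OCc3ccc(OC)cc3)CCC2=C1C(=O)C(O[Si](C(C)C)(C(C)C)C(C)C)=C(C)[C@@]2(C)C=C | intermediate
27 | but-2-yn-1-ol | CC#CCO | starting material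
28 | tert-butyl(but-2-yn-1-yloxy)dimethylsilane | CC#CCO[Si](C)(C)C(C)(C)C | intermediate
29 | (E)-[4-(tert-butyldimethylsilyloxy)but-2-en-2-yl]chlorobis(cyclopentadienyl)zirconium | C/C(=C\CO[Si](C)(C)C(C)(C)C)[Zr](Cl)(C1C=CC=C1)C1C=CC=C1 | intermediate
30 | (E)-tert-butyl[(3-iodobut-2-en-1-yl)oxy]dimethylsilane | C/C(I)=C\CO[Si](C)(C)C(C)(C)C | intermediate
31 | 9-{2-[(1S,6S,7R)-6-[(4-methoxybenzyl)oxy]-1,2,7-trimethyl-4-oxo-3-[(triisopropylsilyl)oxy]-1,4,5,6,7,8-hexahydronaphthalen-1-yl]ethyl}-9-borabicyclo[3.3.1]nonane (configured as 26) | C[C@H]1[C@@H](OCc3ccc(OC)cc3)CCC2=C1C(=O)C(O[Si](C(C)C)(C(C)C)C(C)C)=C(C)[C@@]2(C)CCB4C5CCCC4CCC5 | intermediate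
32 | (4S,7S,8R)-4-[(E)-5-(tert-butyldimethylsilyloxy)-3-methylpent-3-en-1-yl]-7-[(4-methoxybenzyl)oxy]-3,4,8-trimethyl-2-[(triisopropylsilyl)oxy]-5,6,7,8-tetrahydronaphthalen-1(4H)-one | C[C@H]1[C@@H](OCc3ccc(OC)cc3)CCC2=C1C(=O)C(O[Si](C(C)C)(C(C)C)C(C)C)=C(C)[C@@]2(C)CC/C(C)=C/CO[Si](C)(C)C(C)(C)C | intermediate
33 | (4S,7S,8R)-4-[(E)-5-(tert-butyldimethylsilyloxy)-3-methylpent-3-en-1-yl]-7-hydroxy-3,4,8-trimethyl-2-[(triisopropylsilyl)oxy]-5,6,7,8-tetrahydronaphthalen-1(4H)-one | C[C@H]1[C@@H](O)CCC2=C1C(=O)C(O[Si](C(C)C)(C(C)C)C(C)C)=C(C)[C@@]2(C)CC/C(C)=C/CO[Si](C)(C)C(C)(C)C | intermediate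
34 | (4S,8R)-4-[(E)-5-(tert-butyldimethylsilyloxy)-3-methylpent-3-en-1-yl]-3,4,8-trimethyl-2-[(triisopropylsilyl)oxy]-5,6-dihydronaphthalene-1,7(4H,8H)-dione | C[C@H]1C(=O)CCC2=C1C(=O)C(O[Si](C(C)C)(C(C)C)C(C)C)=C(C)[C@@]2(C)CC/C(C)=C/CO[Si](C)(C)C(C)(C)C | intermediate
35 | (S)-4-[(E)-5-(tert-butyldimethylsilyloxy)-3-methylpent-3-en-1-yl]-3,4,8-trimethyl-2-[(triisopropylsilyl)oxy]-7-[(trimethylsilyl)oxy]-5,6-dihydronaphthalen-1(4H)-one | CC1=C(O[Si](C)(C)C)CCC2=C1C(=O)C(O[Si](C(C)C)(C(C)C)C(C)C)=C(C)[C@@]2(C)CC/C(C)=C/CO[Si](C)(C)C(C)(C)C | intermediate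
36 | (4S,8S)-4-[(E)-5-(tert-butyldimethylsilyloxy)-3-methylpent-3-en-1-yl]-8-(hydroxymethyl)-3,4,8-trimethyl-2-[(triisopropylsilyl)oxy]-5,6-dihydronaphthalene-1,7(4H,8H)-dione | OC[C@@]1(C)C(=O)CCC2=C1C(=O)C(O[Si](C(C)C)(C(C)C)C(C)C)=C(C)[C@@]2(C)CC/C(C)=C/CO[Si](C)(C)C(C)(C)C | intermediate
37 | [(1S,5S)-5-[(E)-5-(tert-butyldimethylsilyloxy)-3-methylpent-3-en-1-yl]-1,5,6-trimethyl-2,8-dioxo-7-[(triisopropylsilyl)oxy]-1,2,3,4,5,8-hexahydronaphthalen-1-yl]methyl acetate | CC(=O)OC[C@@]1(C)C(=O)CCC2=C1C(=O)C(O[Si](C(C)C)(C(C)C)C(C)C)=C(C)[C@@]2(C)CC/C(C)=C/CO[Si](C)(C)C(C)(C)C | intermediate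
38 | CNP0512382.1, [(1S,5S)-7-hydroxy-5-[(E)-5-hydroxy-3-methylpent-3-en-1-yl]-1,5,6-trimethyl-2,8-dioxo-1,2,3,4,5,8-hexahydronaphthalen-1-yl]methyl acetate (4S,8S in the core numbering) | CC(=O)OC[C@@]1(C)C(=O)CCC2=C1C(=O)C(O)=C(C)[C@@]2(C)CC/C(C)=C/CO | target

**Totals**

Total step count: 21. Longest linear sequence: 16 steps (steps 1–5, 9–12 and 15–21).

**Steps most likely to fail, each with one fallback**

Step 9. Face selectivity when 17 adds to 16 (methyl face versus alkynyl face) may be poor, and this would be relayed by the electrocyclic sequence into a mixture at C4. The 6π closure at the fully substituted triene terminus may also be slow, and bromination/elimination may lose its regiocontrol toward C8. The fallback sets out from 7 and 16 and returns at 22. The sequence is run stepwise instead of as a relay: 17 is added to 16 at −78 °C and the alkoxide is protonated cold with AcOH, so that the neutral tertiary cyclobutenol F1 can be isolated and freed by chromatography from the diastereomers in which the cyclohexenyl group is cis to the C4 methyl. Pure cyclobutenol F1 is then ionised again (KH, THF, 0 → 20 °C) to trigger ring opening and 6π closure, and the enolate is brominated and dehydrobrominated as in the main route to give 22.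

Step 19. Enantiofacial discrimination at C8 by the chiral Lewis acid may be poor on this hindered dienyl silyl enol ether, or simple protodesilylation back to 34 may compete. The fallback sets out from 35 and returns at 36. Hydroxymethylation without chiral ligand (aq. HCHO, Yb(OTf)3, THF/H2O) should give 36 together with the C8-epimeric hydroxymethyl dione F2. The two are diastereomers because C4 is fixed, so they can be separated by chromatography. The C8 epimer F2 is recycled by base-induced retro-aldol loss of formaldehyde (DBU, toluene, 60 °C) to 34, which is silylated again to 35.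

Step 15. Competing 1,2-reduction of the dienone carbonyl by 9-BBN, or sluggish hydroboration of the neopentyl-type vinyl group, may erode the coupling. The fallback sets out from 25 and returns at 32, bypassing 26. Sonogashira coupling of alkyne 25 with 30 (PdCl2(PPh3)2, CuI, Et3N) gives the enyne F3. The triple bond of enyne F3 is then saturated with diimide (2-nitrobenzenesulfonyl hydrazide, Et3N, CH2Cl2, 20 °C), which reduces the alkyne and the derived cis-disubstituted alkene but should leave the trisubstituted and tetrasubstituted alkenes and the carbonyl group untouched.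

**Further compounds**

F1 | step 9 | 1-[(5S,6R)-5-[(4-methoxybenzyl)oxy]-6-methylcyclohex-1-en-1-yl]-3,4-dimethyl-4-[(trimethylsilyl)ethynyl]cyclobut-2-en-1-ol, cyclohexenyl group trans to the C4 methyl | C[C@@H]1C(=CCC[C@@H]1OCc1ccc(OC)cc1)[C@]2(O)C=C(C)[C@]2(C)C#C[Si](C)(C)C
F2 | step 19 | (4S,8R)-4-[(E)-5-(tert-butyldimethylsilyloxy)-3-methylpent-3-en-1-yl]-8-(hydroxymethyl)-3,4,8-trimethyl-2-[(triisopropylsilyl)oxy]-5,6-dihydronaphthalene-1,7(4H,8H)-dione | OC[C@]1(C)C(=O)CCC2=C1C(=O)C(O[Si](C(C)C)(C(C)C)C(C)C)=C(C)[C@@]2(C)CC/C(C)=C/CO[Si](C)(C)C(C)(C)C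
F3 | step 15 | (4S,7S,8R)-4-[(E)-5-(tert-butyldimethylsilyloxy)-3-methylpent-3-en-1-yn-1-yl]-7-[(4-methoxybenzyl)oxy]-3,4,8-trimethyl-2-[(triisopropylsilyl)oxy]-5,6,7,8-tetrahydronaphthalen-1(4H)-one | C[C@H]1[C@@H](OCc3ccc(OC)cc3)CCC2=C1C(=O)C(O[Si](C(C)C)(C(C)C)C(C)C)=C(C)[C@@]2(C)C#C/C(C)=C/CO[Si](C)(C)C(C)(C)C
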